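**Strategy.** The trimethylcyclohexene ring is built by a [4+2] Schweizer annulation and then joined to an enantiopure chromane. With the ring numbered C1 (chain-bearing olefinic carbon), C2 (methyl-bearing olefinic carbon), C3–C5 (methylenes) and C6 (gem-dimethyl carbon), C1 is carried as a ketone flanked by C6 and C2, and C5 as an aldehyde. The enolate of 2,2-dimethyl-3-oxopentanal adds through C2 to vinyltriphenylphosphonium bromide (C2–C3 bond), and the resulting ylide closes the ring by Wittig reaction with the aldehyde (C4–C5 bond), so the two-carbon unit C3–C4 is inserted in one operation. The ketone then becomes the enol triflate that receives the side chain; the chromane centre comes from a Sharpless epoxidation.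

Key step: step 2

Remark: 8 and 9 are racemic at the methyl-bearing ring carbon; this centre becomes sp2 in step 4.
Remark: the facial sense of the epoxidation in step 10 is assigned by analogy with geraniol, which gives the (2S,3S)-epoxy alcohol with L-(+)-diethyl tartrate.
Remark: 1, 2, 5, 12, 16 and 17 are taken as commercial.

**Step 1**
Reactants: 1 4-(2-methylprop-1-en-1-yl)morpholine; 2 propanoyl chloride
Product: 4 2,2-dimethyl-3-oxopentanal, via iminium chloride 3 (not isolated)
Conditions: Et2O, 0 °C to rt; then aq. HCl, rt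
Reagents that add atoms: water, O
Why: Stork enamine C-acylation should occur at the β-carbon of the aldehyde enamine, and the resulting iminium salt, which has no α-hydrogen, is hydrolysed to the β-keto aldehyde.

**Step 2**
Reactants: 4 2,2-dimethyl-3-oxopentanal; 5 vinyltriphenylphosphonium bromide
Product: 8 2,2,6-trimethylcyclohex-3-en-1-one (racemic), via sodium enolate 6 (not isolated), via phosphorus ylide 7 (not isolated)
Conditions: NaH, 5 (1.2 equiv), THF/DMF, slow addition of 4 at 0 °C; then 60 °C
Reagents that add atoms: none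
Why: NaH removes a proton from the only enolisable position of 4 (the ketone CH2; the aldehyde sits on a quaternary carbon), the enolate carbon adds to the terminal carbon of the vinylphosphonium salt to give the non-stabilised ylide 7, and the ylide carbon attacks the neopentyl aldehyde and expels Ph3PO via the oxaphosphetane. This is the Schweizer annulation, a conjugate addition followed by intramolecular Wittig olefination, a known way to make cycloalkenes from enolates that carry a second carbonyl group. The six-membered carbocycle is closed in the Wittig event by 6-exo-trig addition of the ylide carbon to the aldehyde C=O, and the ring can only hold the cis alkene. The one new stereocentre, the methyl-bearing carbon, is formed without control as a racemate, which is harmless because it becomes sp2 in step 4. The step needs C- instead of O-attack of the enolate and conjugate addition faster than intermolecular aldol addition; the soft phosphonium acceptor favours carbon, slow addition of 4 to NaH and excess 5 should trap the enolate as it forms, and aldol adducts of the hindered non-enolisable aldehyde should revert. Regiochemistry is unambiguous because 4 has a single acidic site and a single aldehyde.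

**Step 3**
Reactants: 8 2,2,6-trimethylcyclohex-3-en-1-one
Product: 9 2,2,6-trimethylcyclohexan-1-one (racemic)
Conditions: H2 (1 atm), Pd/C, pentane, rt
Reagents that add atoms: none
Why: Catalytic hydrogenation should saturate the isolated cis-disubstituted ring alkene and leave the hindered ketone untouched.

**Step 4**
Reactants: 9 2,2,6-trimethylcyclohexan-1-one
Product: 11 2,6,6-trimethylcyclohex-1-en-1-yl trifluoromethanesulfonate, via lithium enolate 10 (not isolated)
Conditions: LDA, THF, −78 °C; then PhNTf2, −78 °C to rt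
Reagents that add atoms: N-phenylbis(trifluoromethanesulfonimide), O=S(=O)(N(c1ccccc1)S(=O)(=O)C(F)(F)F)C(F)(F)F
Why: The ketone has a single α-hydrogen, so enolisation is regiospecific and O-triflation (enol triflate formation) fixes the tetrasubstituted C1=C2 alkene of the ring.

**Step 5**
Reactants: 11 2,6,6-trimethylcyclohex-1-en-1-yl trifluoromethanesulfonate; 12 (4-bromobut-1-yn-1-yl)trimethylsilane
Product: 14 trimethyl[4-(2,6,6-trimethylcyclohex-1-en-1-yl)but-1-yn-1-yl]silane, via alkylzinc bromide 13 (not isolated)
Conditions: 12, Zn dust, I2 (5 mol%), DMA, 70 °C; then 11, Pd(dppf)Cl2 (5 mol%), THF, 60 °C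
Reagents that add atoms: none
Why: Negishi sp3–sp2 cross-coupling of a primary alkylzinc with the enol triflate should form the C1–side-chain bond, the bidentate ligand suppressing β-hydride elimination and the silyl group masking the alkyne.

**Step 6**
Reactants: 14 trimethyl[4-(2,6,6-trimethylcyclohex-1-en-1-yl)but-1-yn-1-yl]silane
Product: 15 2-(but-3-yn-1-yl)-1,3,3-trimethylcyclohex-1-ene
Conditions: K2CO3, MeOH, rt
Reagents that add atoms: none
Why: Base-catalysed methanolysis of the alkynyl–silicon bond frees the terminal alkyne (protodesilylation).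

**Step 7**
Reactants: 16 methyl 4-hydroxy-3-iodobenzoate; 17 prop-2-en-1-ol
Product: 18 methyl 4-hydroxy-3-(3-oxopropyl)benzoate
Conditions: Pd(OAc)2 (3 mol%), Bu4NCl, NaHCO3, DMF, 45 °C
Reagents that add atoms: none
Why: Jeffery–Heck arylation of allyl alcohol with β-hydride elimination toward the carbinol carbon delivers the 3-arylpropanal, which is expected to sit largely as its lactol with the ortho phenol.

**Step 8**
Reactants: 18 methyl 4-hydroxy-3-(3-oxopropyl)benzoate
Product: 19 methyl 3-(but-3-yn-1-yl)-4-hydroxybenzoate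
Conditions: dimethyl (1-diazo-2-oxopropyl)phosphonate, K2CO3, MeOH, rt
Reagents that add atoms: dimethyl (1-diazo-2-oxopropyl)phosphonate, COP(=O)(OC)C(=[N+]=[N-])C(C)=O
Why: Ohira–Bestmann homologation converts the aldehyde, released from the lactol under the basic conditions, into the terminal alkyne.

**Step 9**
Reactants: 19 methyl 3-(but-3-yn-1-yl)-4-hydroxybenzoate
Product: 21 methyl 4-hydroxy-3-[(3E)-5-hydroxy-3-methylpent-3-en-1-yl]benzoate, via alkenylalane 20 (not isolated)
Conditions: Me3Al (4 equiv), Cp2ZrCl2 (25 mol%), CH2Cl2, 0 °C to rt; then n-BuLi, THF, −78 °C; (CH2O)n, −78 °C to rt; aq. HCl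
Reagents that add atoms: trimethylaluminium, C[Al](C)C; paraformaldehyde (as formaldehyde), C=O
Why: Negishi zirconium-catalysed methylalumination adds methyl and aluminium syn across the alkyne with methyl at the internal carbon, and the derived alanate adds to formaldehyde with retention, which should give the (E)-trisubstituted allylic alcohol.

**Step 10**
Reactants: 21 methyl 4-hydroxy-3-[(3E)-5-hydroxy-3-methylpent-3-en-1-yl]benzoate
Product: 23 methyl (2R)-2-[(1S)-1,2-dihydroxyethyl]-2-methylchromane-6-carboxylate, via epoxy alcohol 22 (not isolated)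
Conditions: Ti(OiPr)4 (1.2 equiv), L-(+)-diethyl tartrate (1.5 equiv), t-BuOOH, 4 Å molecular sieves, CH2Cl2, −20 °C; then rt
Reagents that add atoms: tert-butyl hydroperoxide, CC(C)(C)OO
Why: Katsuki–Sharpless epoxidation of this geraniol-type (E)-allylic alcohol with L-(+)-diethyl tartrate should give the (2S,3S)-epoxy alcohol 22, and the titanium-activated epoxide is then opened by the pendant phenol at the tertiary carbon (6-exo, inversion), which sets (R) at chromane C2 while the secondary carbinol keeps (S).

**Step 11**
Reactants: 23 methyl (2R)-2-[(1S)-1,2-dihydroxyethyl]-2-methylchromane-6-carboxylate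
Product: 24 methyl (2R)-2-formyl-2-methylchromane-6-carboxylate
Conditions: NaIO4, THF/H2O, 0 °C to rt
Reagents that add atoms: none
Why: Periodate glycol cleavage removes the terminal carbon and leaves an aldehyde on a quaternary carbon that cannot epimerise.

**Step 12**
Reactants: 24 methyl (2R)-2-formyl-2-methylchromane-6-carboxylate
Product: 25 methyl (2R)-2-[(E)-2-iodoethenyl]-2-methylchromane-6-carboxylate
Conditions: CrCl2 (6 equiv), CHI3 (2 equiv), THF, 0 °C to rt
Reagents that add atoms: iodoform, IC(I)I
Why: Takai olefination should convert the hindered aldehyde into the (E)-iodoalkene, the bulky quaternary substituent reinforcing the E preference.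

**Step 13**
Reactants: 15 2-(but-3-yn-1-yl)-1,3,3-trimethylcyclohex-1-ene; 25 methyl (2R)-2-[(E)-2-iodoethenyl]-2-methylchromane-6-carboxylate
Product: 27 methyl (2R)-2-methyl-2-[(1E,3E)-4-methyl-6-(2,6,6-trimethylcyclohex-1-en-1-yl)hexa-1,3-dien-1-yl]chromane-6-carboxylate, via alkenylalane 26 (not isolated)
Conditions: 15 (1.3 equiv), Me3Al, Cp2ZrCl2 (25 mol%), ClCH2CH2Cl, rt; then 25, ZnCl2, Pd(PPh3)4 (5 mol%), THF, rt
Reagents that add atoms: trimethylaluminium, C[Al](C)C
Why: Negishi methylalumination of the terminal alkyne (syn, methyl internal) followed by palladium/zinc-cocatalysed alkenyl–alkenyl cross-coupling proceeds with retention at both partners and should give the (E,E)-diene, the tetrasubstituted ring alkene and the ester being inert at rt.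

**Step 14**
Reactants: 27 methyl ester of the target
Product: 28 (2R)-2-methyl-2-[(1E,3E)-4-methyl-6-(2,6,6-trimethylcyclohex-1-en-1-yl)hexa-1,3-dien-1-yl]chromane-6-carboxylic acid
Conditions: LiOH, THF/MeOH/H2O, rt; then aq. HCl to pH 3
Reagents that add atoms: lithium hydroxide, [Li+].[OH-]
Why: Saponification of the aryl methyl ester leaves the diene, the ring alkene and the quaternary stereocentre untouched.

**Compound list**
1 | 4-(2-methylprop-1-en-1-yl)morpholine | CC(C)=CN1CCOCC1 | starting material
2 | propanoyl chloride | CCC(=O)Cl | starting material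
3 | 4-(2,2-dimethyl-3-oxopentylidene)morpholin-4-ium chloride | CCC(=O)C(C)(C)C=[N+]1CCOCC1.[Cl-] | intermediate
4 | 2,2-dimethyl-3-oxopentanal | CCC(=O)C(C)(C)C=O | intermediate
5 | vinyltriphenylphosphonium bromide | C=C[P+](c1ccccc1)(c1ccccc1)c1ccccc1.[Br-] | starting material
6 | sodium 4,4-dimethyl-5-oxopent-2-en-3-olate | CC=C([O-])C(C)(C)C=O.[Na+] | intermediate
7 | 2,2,4-trimethyl-3-oxo-6-(triphenylphosphoranylidene)hexanal | CC(CC=P(c1ccccc1)(c1ccccc1)c1ccccc1)C(=O)C(C)(C)C=O | intermediate
8 | 2,2,6-trimethylcyclohex-3-en-1-one (racemic) | CC1CC=CC(C)(C)C1=O | intermediate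
9 | 2,2,6-trimethylcyclohexan-1-one (racemic) | CC1CCCC(C)(C)C1=O | intermediate
10 | lithium 2,6,6-trimethylcyclohex-1-en-1-olate | CC1=C([O-])C(C)(C)CCC1.[Li+] | intermediate
11 | 2,6,6-trimethylcyclohex-1-en-1-yl trifluoromethanesulfonate | CC1=C(OS(=O)(=O)C(F)(F)F)C(C)(C)CCC1 | intermediate
12 | (4-bromobut-1-yn-1-yl)trimethylsilane | C[Si](C)(C)C#CCCBr | starting material
13 | [4-(trimethylsilyl)but-3-yn-1-yl]zinc bromide | C[Si](C)(C)C#CCC[Zn]Br | intermediate
14 | trimethyl[4-(2,6,6-trimethylcyclohex-1-en-1-yl)but-1-yn-1-yl]silane | C[Si](C)(C)C#CCCC1=C(C)CCCC1(C)C | intermediate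
15 | 2-(but-3-yn-1-yl)-1,3,3-trimethylcyclohex-1-ene | C#CCCC1=C(C)CCCC1(C)C | intermediate
16 | methyl 4-hydroxy-3-iodobenzoate | COC(=O)c1ccc(O)c(I)c1 | starting material
17 | prop-2-en-1-ol | C=CCO | starting material
18 | methyl 4-hydroxy-3-(3-oxopropyl)benzoate | COC(=O)c1ccc(O)c(CCC=O)c1 | intermediate
19 | methyl 3-(but-3-yn-1-yl)-4-hydroxybenzoate | COC(=O)c1ccc(O)c(CCC#C)c1 | intermediate
20 | methyl 4-[(dimethylalumanyl)oxy]-3-[(3E)-4-(dimethylalumanyl)-3-methylbut-3-en-1-yl]benzoate | COC(=O)c1ccc(O[Al](C)C)c(CC/C(C)=C/[Al](C)C)c1 | intermediate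
21 | methyl 4-hydroxy-3-[(3E)-5-hydroxy-3-methylpent-3-en-1-yl]benzoate | COC(=O)c1ccc(O)c(CC/C(C)=C/CO)c1 | intermediate
22 | methyl 4-hydroxy-3-{2-[(2S,3S)-3-(hydroxymethyl)-2-methyloxiran-2-yl]ethyl}benzoate | OC[C@@H]1O[C@@]1(C)CCc1cc(C(=O)OC)ccc1O | intermediate
23 | methyl (2R)-2-[(1S)-1,2-dihydroxyethyl]-2-methylchromane-6-carboxylate | OC[C@H](O)[C@@]1(C)CCc2cc(C(=O)OC)ccc2O1 | intermediate
24 | methyl (2R)-2-formyl-2-methylchromane-6-carboxylate | O=C[C@@]1(C)CCc2cc(C(=O)OC)ccc2O1 | intermediate
25 | methyl (2R)-2-[(E)-2-iodoethenyl]-2-methylchromane-6-carboxylate | I/C=C/[C@@]1(C)CCc2cc(C(=O)OC)ccc2O1 | intermediate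
26 | dimethyl[(1E)-2-methyl-4-(2,6,6-trimethylcyclohex-1-en-1-yl)but-1-en-1-yl]alumane | CC1=C(CC/C(C)=C/[Al](C)C)C(C)(C)CCC1 | intermediate
27 | methyl (2R)-2-methyl-2-[(1E,3E)-4-methyl-6-(2,6,6-trimethylcyclohex-1-en-1-yl)hexa-1,3-dien-1-yl]chromane-6-carboxylate | CC1=C(CC/C(C)=C/C=C/[C@@]2(C)CCc3cc(C(=O)OC)ccc3O2)C(C)(C)CCC1 | intermediate
28 | (2R)-2-methyl-2-[(1E,3E)-4-methyl-6-(2,6,6-trimethylcyclohex-1-en-1-yl)hexa-1,3-dien-1-yl]chromane-6-carboxylic acid | CC1=C(CC/C(C)=C/C=C/[C@@]2(C)CCc3cc(C(=O)O)ccc3O2)C(C)(C)CCC1 | target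

**Total step count:** 14. **Longest linear sequence:** 8 steps (1–6, 13, 14, or equally 7–14).

**Steps most likely to fail**

Step 2. The enolate may add to the aldehyde of a second molecule and oligomerise instead of adding to the phosphonium salt. It may also attack through oxygen, which after Wittig closure would give a pyran, and the volatile product may be lost on isolation. The fallback sets out from 2 and comes back at 9, and still forms both ring bonds in one operation. Compound 2 is converted with isopropenylmagnesium bromide (CuI cat., THF, −78 °C) into 2-methylpent-1-en-3-one F1. Silylation (TMSOTf, Et3N) gives the siloxydiene trimethyl{[(3Z)-2-methylpenta-1,3-dien-3-yl]oxy}silane F2. Diels–Alder reaction of F2 with phenyl vinyl sulfone as an ethylene equivalent (toluene, 110 °C) should give trimethyl{[2,6-dimethyl-4-(phenylsulfonyl)cyclohex-1-en-1-yl]oxy}silane F3. Fluoride-induced regiospecific enolate formation and methylation (BnMe3NF, MeI, THF) would install the gem-dimethyl carbon and give 2,2,6-trimethyl-4-(phenylsulfonyl)cyclohexan-1-one F4. Reductive desulfonylation (Mg, MeOH) then returns 9.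

Step 10. The free phenol may bind titanium and erode the rate or the enantioselectivity of the epoxidation, and ring opening may start before the epoxidation is complete. The fallback sets out from 21 and comes back at 23. The phenoxide is silylated selectively (NaH, 1 equiv; TBSCl, THF) to methyl 4-[(tert-butyldimethylsilyl)oxy]-3-[(3E)-5-hydroxy-3-methylpent-3-en-1-yl]benzoate F5. Catalytic Sharpless epoxidation (Ti(OiPr)4 5 mol%, L-(+)-diethyl tartrate, t-BuOOH, −20 °C) should give methyl 4-[(tert-butyldimethylsilyl)oxy]-3-{2-[(2S,3S)-3-(hydroxymethyl)-2-methyloxiran-2-yl]ethyl}benzoate F6. Desilylation (Bu4NF, AcOH) followed by camphorsulfonic acid in CH2Cl2 closes the chromane with inversion and gives 23.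

Step 9. Butyllithium or the alanate may attack the methyl ester during the capture of formaldehyde, and the aluminium phenoxide may slow the carboalumination. The fallback sets out from 19 and comes back at 21. Methylalumination as in step 9 is quenched with I2 to give methyl 4-hydroxy-3-[(3E)-4-iodo-3-methylbut-3-en-1-yl]benzoate F7. Nozaki–Hiyama–Kishi addition of the derived alkenylchromium species to paraformaldehyde (CrCl2, NiCl2 cat., DMF, rt) then gives 21 without any organolithium.

**Further compounds**
F1 | step 2 | 2-methylpent-1-en-3-one | CCC(=O)C(C)=C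
F2 | step 2 | trimethyl{[(3Z)-2-methylpenta-1,3-dien-3-yl]oxy}silane | C/C=C(\O[Si](C)(C)C)C(C)=C
F3 | step 2 | trimethyl{[2,6-dimethyl-4-(phenylsulfonyl)cyclohex-1-en-1-yl]oxy}silane | CC1CC(S(=O)(=O)c2ccccc2)CC(C)=C1O[Si](C)(C)C
F4 | step 2 | 2,2,6-trimethyl-4-(phenylsulfonyl)cyclohexan-1-one | CC1CC(S(=O)(=O)c2ccccc2)CC(C)(C)C1=O
F5 | step 10 | methyl 4-[(tert-butyldimethylsilyl)oxy]-3-[(3E)-5-hydroxy-3-methylpent-3-en-1-yl]benzoate | COC(=O)c1ccc(O[Si](C)(C)C(C)(C)C)c(CC/C(C)=C/CO)c1
F6 | step 10 | methyl 4-[(tert-butyldimethylsilyl)oxy]-3-{2-[(2S,3S)-3-(hydroxymethyl)-2-methyloxiran-2-yl]ethyl}benzoate | OC[C@@H]1O[C@@]1(C)CCc1cc(C(=O)OC)ccc1O[Si](C)(C)C(C)(C)C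
F7 | step 9 | methyl 4-hydroxy-3-[(3E)-4-iodo-3-methylbut-3-en-1-yl]benzoate | COC(=O)c1ccc(O)c(CC/C(C)=C/I)c1
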